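Ring A is disconnected at C7–C8 and C4a–C8a. It is a 1,2,3,5-tetraoxygenated benzene in which C7, C6, C5 (with its methoxy group), C4a and the C4 carbonyl map onto a 4-methoxy-2-pyranone, while C8 (with its methoxy group) and C8a are the two carbons of methoxyacetate. In one operation an ester enolate opens the lactone at C7, and the enolate thus released closes ring A by Claisen condensation onto C8a, leaving the C8a hydroxyl as the only phenol ortho to the C4 carbonyl. The precursor is a 4-methoxy-2-pyranone whose position 6 (future C4) carries C3 and C2 as a dimethyl enediol ether bearing the 2-methoxyphenyl ring B.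

Key step: step 5

Remark: atom labels C2 to C8a are those of the chromone of the target. The enediol ether is drawn with Z geometry (methoxy groups cis), the isomer expected from a chelated enolate. The E isomer would serve equally, because the key step leaves this alkene untouched and ring C closure passes through a protonated enone that rotates freely.

Step 1
Reactants: 1 4-methoxy-6-methyl-2H-pyran-2-one; 2 methyl 2-methoxybenzoate
Product: 3 4-methoxy-6-[2-(2-methoxyphenyl)-2-oxoethyl]-2H-pyran-2-one
Conditions: LiN(iPr)2 (2.2 equiv), THF, −78 °C; then 2, −78 → 0 °C; aq. HCl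
Reagents that add atoms: none
Why: Lateral (vinylogous) deprotonation of the 6-methyl group gives a dienolate that undergoes a crossed Claisen acylation with the non-enolisable ester, and the second equivalent of base converts the more acidic product ketone into its enolate, which prevents a second acylation.

Step 2
Reactants: 3 4-methoxy-6-[2-(2-methoxyphenyl)-2-oxoethyl]-2H-pyran-2-one
Product: 4 6-[1-diazo-2-(2-methoxyphenyl)-2-oxoethyl]-4-methoxy-2H-pyran-2-one
Conditions: 4-AcNHC6H4SO2N3, DBU, MeCN, 0 → 23 °C
Reagents that add atoms: 4-acetamidobenzenesulfonyl azide, CC(=O)Nc1ccc(cc1)S(=O)(=O)N=[N+]=[N-]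
Why: Regitz diazo transfer, since the methylene between the aryl ketone and the pyranone (a vinylogous β-keto ester) is acidic enough for DBU and its enolate attacks the terminal nitrogen of the sulfonyl azide, after which the sulfonamide is expelled.

Step 3
Reactants: 4 6-[1-diazo-2-(2-methoxyphenyl)-2-oxoethyl]-4-methoxy-2H-pyran-2-one
Product: 5 4-methoxy-6-[1-methoxy-2-(2-methoxyphenyl)-2-oxoethyl]-2H-pyran-2-one (racemic)
Conditions: Rh2(OAc)4 (1 mol %), MeOH–CH2Cl2 (1:2), 23 °C, slow addition of 4
Reagents that add atoms: methanol, CO
Why: Carbenoid O–H insertion, in which Rh2(OAc)4 turns the stabilised diazo ketone into an electrophilic rhodium carbenoid that methanol, present in large excess, should trap through an oxonium ylide and proton shift; the new stereocenter is racemic and is erased in step 4.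

Step 4
Reactants: 5 4-methoxy-6-[1-methoxy-2-(2-methoxyphenyl)-2-oxoethyl]-2H-pyran-2-one
Product: 6 6-[(Z)-1,2-dimethoxy-2-(2-methoxyphenyl)ethenyl]-4-methoxy-2H-pyran-2-one
Conditions: Cs2CO3, Me2SO4, DMF, 0 → 23 °C
Reagents that add atoms: dimethyl sulfate, COS(=O)(=O)OC
Why: O-alkylation of an enolate, in which the C–H flanked by ketone, methoxy group and pyranone is removed by carbonate and the weakly paired caesium enolate in DMF should react with the hard electrophile at the ketone oxygen, because the carbon terminus is fully substituted.

Step 5
Reactants: 6 6-[(Z)-1,2-dimethoxy-2-(2-methoxyphenyl)ethenyl]-4-methoxy-2H-pyran-2-one; 7 methyl methoxyacetate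
Product: 9 (2Z)-1-(2,4-dihydroxy-3,6-dimethoxyphenyl)-2,3-dimethoxy-3-(2-methoxyphenyl)prop-2-en-1-one, via ring-opened keto ester 8 (not isolated)
Conditions: 7 (3.2 equiv), LiN(iPr)2 (3.0 equiv), THF, −78 °C; then 6, −78 → 23 °C (50 °C if closure is slow); AcOH, 0 °C
Reagents that add atoms: none
Why: Proposed new method: the lithium enolate of 7 should add through its α-carbon (future C8) to the lactone carbonyl of 6 (future C7), and collapse of the adduct cleaves the ring C–O bond to give keto ester 8 as the lithium enolate of the C4 ketone, whose α-carbon C4a stays cis to C7 across the C5=C6 bond. On warming, C4a should attack the ester carbonyl C8a in a Claisen (Dieckmann-type) condensation, a 6-exo-trig closure of ring A with the enolate double bond outside the ring, after which methoxide leaves and the cyclohexenetrione enolises to the bis-phenoxide of 9, an aromatisation that makes the sequence irreversible. The closest known reaction types are the base-induced opening of polyketide-type 2-pyranones followed by Claisen cyclisation to acylphloroglucinols, and the carbanion-induced transformation of 2-pyranones into benzenes; what is new is that one external ester enolate supplies both the nucleophile that opens the lactone and the electrophile that closes the ring. No stereocenter is formed, the racemic centre C8 of 8 being lost on enolisation. The step needs attack at the lactone carbonyl instead of the conjugate pyranone positions, which the lithium counter-ion, the low temperature and the bulky tetrasubstituted alkene at pyranone position 6 should secure, and it needs Claisen instead of aldol closure, which follows because the aldol adduct of C8 with the C4 ketone cannot aromatise and reverts. Three equivalents of enolate cover the addition and the acidic sites that appear, the enediol ether offers no acidic hydrogen, and the C5 methyl ether leaves the C8a hydroxyl as the only phenol able to close ring C.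

Step 6
Reactants: 9 (2Z)-1-(2,4-dihydroxy-3,6-dimethoxyphenyl)-2,3-dimethoxy-3-(2-methoxyphenyl)prop-2-en-1-one
Product: 10 7-hydroxy-3,5,8-trimethoxy-2-(2-methoxyphenyl)-4H-chromen-4-one
Conditions: TsOH·H2O (0.2 equiv), PhMe, 80 °C
Reagents that add atoms: none
Why: Oxa-Michael addition–elimination on a β-methoxy enone (6-endo-trig), the vinylogous-ester counterpart of the acid cyclodehydration of 2-hydroxyphenyl 1,3-diketones to flavones, in which the C8a phenol adds to C2 of the protonated enone and methanol is lost to give the 4-pyranone ring C.

Step 7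
Reactants: 10 7-hydroxy-3,5,8-trimethoxy-2-(2-methoxyphenyl)-4H-chromen-4-one
Product: 11 3,5,7,8-tetramethoxy-2-(2-methoxyphenyl)-4H-chromen-4-one
Conditions: Me2SO4, K2CO3, acetone, reflux
Reagents that add atoms: dimethyl sulfate, COS(=O)(=O)OC
Why: Williamson ether synthesis on the C7 phenol, the only hydroxyl left and one made acidic by its para relationship to the C4 carbonyl.

Compound list
1 | 4-methoxy-6-methyl-2H-pyran-2-one | COC1=CC(=O)OC(C)=C1 | starting material
2 | methyl 2-methoxybenzoate | COC(=O)c1ccccc1OC | starting material
3 | 4-methoxy-6-[2-(2-methoxyphenyl)-2-oxoethyl]-2H-pyran-2-one | COc1ccccc1C(=O)Cc1cc(OC)cc(=O)o1 | intermediate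
4 | 6-[1-diazo-2-(2-methoxyphenyl)-2-oxoethyl]-4-methoxy-2H-pyran-2-one | COc1ccccc1C(=O)C(=[N+]=[N-])c1cc(OC)cc(=O)o1 | intermediate
5 | 4-methoxy-6-[1-methoxy-2-(2-methoxyphenyl)-2-oxoethyl]-2H-pyran-2-one (racemic) | COc1ccccc1C(=O)C(OC)c1cc(OC)cc(=O)o1 | intermediate
6 | 6-[(Z)-1,2-dimethoxy-2-(2-methoxyphenyl)ethenyl]-4-methoxy-2H-pyran-2-one | COc1ccccc1/C(OC)=C(/OC)c1cc(OC)cc(=O)o1 | intermediate
7 | methyl methoxyacetate | COCC(=O)OC | starting material
8 | methyl (4E,8Z)-2,5,8,9-tetramethoxy-9-(2-methoxyphenyl)-3,7-dioxonona-4,8-dienoate (racemic at C2; present in the flask as its lithium enolate, not isolated) | COc1ccccc1/C(OC)=C(/OC)C(=O)C/C(OC)=C\C(=O)C(OC)C(=O)OC | intermediate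
9 | (2Z)-1-(2,4-dihydroxy-3,6-dimethoxyphenyl)-2,3-dimethoxy-3-(2-methoxyphenyl)prop-2-en-1-one | COc1ccccc1/C(OC)=C(/OC)C(=O)c1c(O)c(OC)c(O)cc1OC | intermediate
10 | 7-hydroxy-3,5,8-trimethoxy-2-(2-methoxyphenyl)-4H-chromen-4-one | COc1ccccc1-c1oc2c(OC)c(O)cc(OC)c2c(=O)c1OC | intermediate
11 | 3,5,7,8-tetramethoxy-2-(2-methoxyphenyl)-4H-chromen-4-one | COc1ccccc1-c1oc2c(OC)c(OC)cc(OC)c2c(=O)c1OC | target

Total step count: 7
Longest linear sequence: 7 steps (1 → 11)

Steps most likely to fail

Step 5. The enolate may add to a conjugate position of the pyranone instead of the lactone carbonyl. The ring-opened intermediate may also rest as a doubly deprotonated keto ester, or revert by retro-Claisen cleavage, instead of closing ring A. The fallback uses the classical acetophenone route and builds ring C last. It sets out from 2 and comes back at 11. Friedel–Crafts acylation of commercial 1,2,3,5-tetramethoxybenzene with methoxyacetyl chloride (AlCl3, CH2Cl2, 0 °C) should give 2-methoxy-1-(2,3,4,6-tetramethoxyphenyl)ethan-1-one F1. With excess AlCl3 at 23 °C, F1 should lose the methyl of the ortho methoxy group flanked by the acyl group and a second methoxy group, giving 1-(2-hydroxy-3,4,6-trimethoxyphenyl)-2-methoxyethan-1-one F2. The lithium dianion of F2 (LiN(SiMe3)2, 4 equiv, THF, −78 → 23 °C) would then be acylated by ester 2 in a crossed Claisen condensation to 1-(2-hydroxy-3,4,6-trimethoxyphenyl)-2-methoxy-3-(2-methoxyphenyl)propane-1,3-dione F3. Acid cyclodehydration of F3 (cat. H2SO4, AcOH, 90 °C) gives 11 directly, with all five methoxy groups in place.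

Step 3. The rhodium carbenoid may be captured by the neighbouring ortho-methoxy oxygen (cyclic oxonium ylide and closure to a benzofuranone) or by the pyranone, in competition with insertion into methanol. The fallback avoids the carbenoid. It sets out from 3 and comes back at 5. The potassium enolate of 3 (KN(SiMe3)2, THF, −78 °C) would be oxidised with 3-phenyl-2-(phenylsulfonyl)oxaziridine to 6-[1-hydroxy-2-(2-methoxyphenyl)-2-oxoethyl]-4-methoxy-2H-pyran-2-one F4. Its hydroxyl would be methylated under neutral conditions (MeI, Ag2O, CH2Cl2) to give 5. Steps 2 and 3 are then not needed.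

Step 4. The extended enolate may be alkylated at carbon, or at the pyranone end of the delocalised system, instead of at the ketone oxygen. The fallback makes the enol ether without an enolate alkylation. It sets out from 5 and comes back at 6. Ketalisation of 5 with MeOSiMe3 and catalytic Me3SiOTf (CH2Cl2, −78 → 0 °C) should give 4-methoxy-6-[1,2,2-trimethoxy-2-(2-methoxyphenyl)ethyl]-2H-pyran-2-one F5, helped by the 2-methoxyphenyl group, which stabilises the oxocarbenium ion. Treatment of F5 with Me3SiOTf and iPr2NEt should then ionise one ketal methoxy group and remove the acidic proton next to the pyranone, giving 6 as a mixture of alkene isomers, both of which are usable.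

Further compounds
F1 | step 5 | 2-methoxy-1-(2,3,4,6-tetramethoxyphenyl)ethan-1-one | COCC(=O)c1c(OC)cc(OC)c(OC)c1OC
F2 | step 5 | 1-(2-hydroxy-3,4,6-trimethoxyphenyl)-2-methoxyethan-1-one | COCC(=O)c1c(OC)cc(OC)c(OC)c1O
F3 | step 5 | 1-(2-hydroxy-3,4,6-trimethoxyphenyl)-2-methoxy-3-(2-methoxyphenyl)propane-1,3-dione (racemic) | COc1ccccc1C(=O)C(OC)C(=O)c1c(OC)cc(OC)c(OC)c1O
F4 | step 3 | 6-[1-hydroxy-2-(2-methoxyphenyl)-2-oxoethyl]-4-methoxy-2H-pyran-2-one (racemic) | COc1ccccc1C(=O)C(O)c1cc(OC)cc(=O)o1
F5 | step 4 | 4-methoxy-6-[1,2,2-trimethoxy-2-(2-methoxyphenyl)ethyl]-2H-pyran-2-one (racemic) | COc1ccccc1C(OC)(OC)C(OC)c1cc(OC)cc(=O)o1
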